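All constants stand for no real mixture; the flask was simulated.

Product in this flask forms one for one from reagent and substrate, by way of the intermediate.

    substrate ⇌ intermediate + leaving ligand (K1 = 2.2 × 10⁻⁴ M, k1 = 0.0040 min⁻¹)
    reagent + intermediate → product (k2 = 280 M⁻¹ min⁻¹)
    crystals ⇌ leaving ligand, rate k3*(cs3 - [leaving ligand]) while solid is left; crystals form when [leaving ligand] > cs3 (cs3 = 0.071 M, k3 = 0.089 min⁻¹)

substrate 0.13 M (in portions, 2); reagent 0.117 M; time 15 d; the portions of substrate follow each other after 6.0 min, the first at the start

- why nothing more happens at 15 d, or that something still does (all of the substrate has reacted / forward and back rates have come level / the reagent has run out first / it is still moving)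
- the product standing at 15 d, as a percentage of the substrate charged
- amount of product if the flask were left three thousand times as long, in percent of the substrate charged

- what is said of leaving ligand includes crystals
- crystals is a solid; its amount is given per volume of the solution
- the reaction counts as stopped when no species that holds the substrate changes by six tenths of a point or more over the second half of the time
- run time (flask): 15 d

1. The end state comes first. The two charges fold into 0.900, the charge ratio: reagent charged per substrate charged. The flask holds less reagent than substrate, so reagent is the limiting reagent, and my reckoning puts product at the ratio itself, 90.0% of the substrate charged.

2. A ratio contains no rates, so its sufficiency needs testing. My reckoning has the leaving ligand released in the flask reach 0.117 M, above the solubility, so crystals hold [leaving ligand] at 0.071 M. By its forward rate alone, substrate ionises with a lifetime of 250 min. Late on in the flask, with [substrate] at 0.0130 M, reagent decays pseudo-first-order with time constant [leaving ligand]/(K1·k2·[substrate]), or 88.7 min. Both are far shorter than 15 d.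

3. Once the reagent in the flask is consumed, my reckoning puts the intermediate in equilibrium with the remaining substrate at 0.0310% of the substrate charged. My reckoning therefore expects the reagent to run out first and waiting to add no product.

4. The forecast says the reagent has run out first, with 90% product at 15 d (range 89.5% to 90%) and 90% after the long wait asked about (range 89.8% to 90.1%). Its grounds include this: “waiting longer adds nothing”.

5. In the simulation of the flask, the reagent has run out first, with 90.0% product at 15 d and 90.0% after the long wait asked about.

6. Product in the flask stands at the charge ratio 0.900, with 0% of the reagent left and 10% of the substrate still there. That substrate remains because of the way back from intermediate and leaving ligand: with that step taken away, conversion of substrate is 100% against 90.0%. The neighbour charged with 0.029 M of reagent has a charge ratio of 0.223; it gives 22.3% product and keeps 77% of its substrate.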